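## Retrosynthetic overview

- The target is traced back to a ring-B α-bromo ketone (axial methyl delivery makes the tertiary alcohol), then to a ring-B enone (reductive α-bromination), then to a spiro cyclohexa-2,5-dienone whose two arms are told apart by a copper-hydride 1,4-reduction that fixes the spiro centre C6.
- The spirodienone is disconnected at C8–C9 and C6–C7 of ring A: a propynyl anion is joined to an aryl bromo triflate, and the new alkyne closes onto the arene in the same flask.
- The enabling feature is the ipso carbon of a para-methoxyphenyl ring (future spiro C6). It is tied through the quaternary C11 and the bromine-bearing C10 to the primary carbon C9, so a propyne unit fixed at C9 places its methyl-bearing carbon (C7) at six-ring distance from that ipso carbon.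
- The aryl bromo triflate comes from anisole and prenol: enantioselective bromochlorination sets the C10–Br centre, and a bromonium-mediated Friedel–Crafts arylation attaches the ring.
- Ring order: ring B enters as the benzene ring of anisole; ring A is closed in step 4, which dearomatises ring B; ring B is then taken from dienone to bromohydrin.

Key step: step 4

Remark: positions follow spiro[5.5]undecane numbering (ring B C1–C5, spiro C6, ring A C7–C11), so the target is (2R,3R,6R,10S)-2,10-dibromo-3,7,11,11-tetramethylspiro[5.5]undec-7-en-3-ol; the descriptor of the C–Br centre made in step 1 changes (2S, 2R, 10S) only through substituent priorities, and ligands and catalysts are taken as available reagents.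

## Route

Step 1
Reactants: 1 3-methylbut-2-en-1-ol (prenol)
Product: 4 (2S)-2-bromo-3-chloro-3-methylbutan-1-ol
Conditions: NBS (1.05 equiv), ClTi(OiPr)3 (1.1 equiv), chiral tridentate Schiff-base amino-alcohol ligand (20 mol %), hexanes, −20 °C
Reagents that add atoms: N-bromosuccinimide (2), O=C1CCC(=O)N1Br; chlorotitanium triisopropoxide (3), CC(C)O[Ti](Cl)(OC(C)C)OC(C)C
Why: Titanium-alkoxide-directed catalytic enantioselective bromochlorination of an allylic alcohol: the bromonium ion forms on the alkene bound to the chiral titanium complex and chloride is delivered anti to the more substituted carbon, so the ligand antipode fixes the secondary C–Br centre (2S) and the tertiary chloride is regiodefined.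

Step 2
Reactants: 4 (2S)-2-bromo-3-chloro-3-methylbutan-1-ol; 5 anisole
Product: 6 (2R)-2-bromo-3-(4-methoxyphenyl)-3-methylbutan-1-ol
Conditions: anisole (5 equiv), (CF3)2CHOH, 0 °C to rt, short reaction time
Reagents that add atoms: none
Why: Friedel–Crafts alkylation through anchimerically assisted ionisation: in the ionising, weakly nucleophilic fluoroalcohol the neighbouring bromine expels chloride to give a configurationally defined bromonium ion, which the para carbon of anisole opens at the tertiary carbon; the C–Br bond is never broken, so the stereocentre is retained.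

Step 3
Reactants: 6 (2R)-2-bromo-3-(4-methoxyphenyl)-3-methylbutan-1-ol
Product: 8 (2R)-2-bromo-3-(4-methoxyphenyl)-3-methylbutyl trifluoromethanesulfonate
Conditions: Tf2O, 2,6-lutidine, CH2Cl2, −78 °C; used at once
Reagents that add atoms: trifluoromethanesulfonic anhydride (7), O=S(=O)(OS(=O)(=O)C(F)(F)F)C(F)(F)F
Why: Standard O-sulfonylation of a primary alcohol with a hindered pyridine base at low temperature; the stereocentre is not touched.

Step 4
Reactants: 8 (2R)-2-bromo-3-(4-methoxyphenyl)-3-methylbutyl trifluoromethanesulfonate
Product: 12 (10S)-10-bromo-7,11,11-trimethylspiro[5.5]undeca-1,4,7-trien-3-one, via aryl alkyne 11 (not isolated)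
Conditions: a) CH3C≡CLi (1.2 equiv), THF, −78 to −20 °C; b) same flask: Tf2NH (to neutralise excess acetylide), H2O (2 equiv), (Ph3P)AuNTf2 (5 mol %), ClCH2CH2Cl added, 50 °C
Reagents that add atoms: 1-propynyllithium (9), [Li]C#CC; water (10), O (its oxygen becomes the carbonyl oxygen through the hemiketal)
Why: Proposed new method: the acetylide displaces the primary triflate by SN2 (C8–C9 bond), and the resulting 2-alkyne is activated by the cationic monovalent gold catalyst and attacked anti by the para-methoxy-activated ipso carbon of the arene at its distal, methyl-bearing carbon (C6–C7 bond), after which water turns the spiro oxocarbenium ion into the dienone with loss of methanol and protodeauration leaves the C7=C8 alkene. The closest known reaction types are the alkynylation of primary triflates with lithium acetylides and the gold-catalysed or halonium-induced dearomative ipso-cyclisation of para-methoxyaryl alkynes to spirotrienones; new are the one-flask merger and the closure to a spiro[5.5] ring on a non-activated 2-alkyne. Ring A closes in the 6-endo-dig mode at the ipso carbon and ring B is dearomatised in the same event. No new stereocentre arises because the two dienone arms are identical, and the C10–Br centre lies outside the reacting atoms and is retained. The step needs ipso rather than ortho attack, which the para-methoxy group and the seven-membered alternative secure, and 6-endo rather than 5-exo closure, which should be favoured because the methyl group stabilises positive charge at the distal alkyne carbon, the electron-withdrawing β-C–Br bond disfavours charge at the proximal carbon, and the gem-dimethyl carbon compresses the tether.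

Step 5
Reactants: 12 (10S)-10-bromo-7,11,11-trimethylspiro[5.5]undeca-1,4,7-trien-3-one
Product: 15 (6R,10S)-10-bromo-7,11,11-trimethylspiro[5.5]undeca-1,7-dien-3-one, via silyl dienol ether 14 (not isolated)
Conditions: Cu(OAc)2 (5 mol %), (R)- or (S)-DTBM-SEGPHOS (5.5 mol %, antipode fixed in a first run), (EtO)2MeSiH (13, 1.1 equiv), toluene, −20 °C; then 1 M HCl, THF, 0 °C
Reagents that add atoms: none
Why: Proposed new method: a bisphosphine–copper hydride adds hydride to the β-carbon of only one of the two diastereotopic enone arms, and the copper dienolate is silylated to a 2-silyloxy-1,3-diene that is no longer an acceptor, so reduction should stop after one arm and acid work-up gives the enone. The ligand is chosen to reduce the arm that is trans to the C10 bromine across ring A (axial on ring A); this is also the less shielded β-carbon, since the other arm is flanked by a C11 methyl and the C7 methyl, so catalyst and substrate control should reinforce each other and set C6 as R. Closest known reaction types: copper-hydride/bisphosphine asymmetric 1,4-reduction of cyclic enones and catalytic enantiotopic-group-selective desymmetrisation of 4,4-disubstituted cyclohexa-2,5-dienones.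

Step 6
Reactants: 15 (6R,10S)-10-bromo-7,11,11-trimethylspiro[5.5]undeca-1,7-dien-3-one
Product: 17 (2R,6R,10S)-2,10-dibromo-7,11,11-trimethylspiro[5.5]undec-7-en-3-one, via silyl enol ether 16 (not isolated)
Conditions: Cu(OAc)2 (5 mol %), 1,2-bis(diphenylphosphino)benzene (5 mol %), (EtO)2MeSiH (1.5 equiv), toluene, rt; then NBS (1.05 equiv), THF, −78 °C
Reagents that add atoms: N-bromosuccinimide (2), O=C1CCC(=O)N1Br
Why: Copper-hydride 1,4-hydrosilylation gives the silyl enol ether regiospecifically towards C2, and electrophilic α-bromination of that enol ether should occur on the face anti to C7 (the ring-A carbon that sits axial on ring B at the spiro centre), giving the equatorial C2 bromide (2R), which is also the thermodynamically preferred epimer of this enolisable centre.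

Step 7
Reactants: 17 (2R,6R,10S)-2,10-dibromo-7,11,11-trimethylspiro[5.5]undec-7-en-3-one
Product: 19 (2R,3R,6R,10S)-2,10-dibromo-3,7,11,11-tetramethylspiro[5.5]undec-7-en-3-ol (target)
Conditions: Me3Al (3 equiv), toluene, −78 to −40 °C; cold quench with aqueous sodium potassium tartrate
Reagents that add atoms: trimethylaluminium (18), C[Al](C)C
Why: 1,2-Addition of trimethylaluminium to a ketone: with excess Me3Al in a hydrocarbon solvent methyl is delivered along the axial trajectory, further favoured here because the equatorial C2 bromine screens the equatorial approach, so methyl becomes axial and the hydroxyl equatorial and trans to bromine (3R); the cold quench is meant to avoid semipinacol ring contraction of the halohydrin aluminate.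

## Compound list

1 | 3-methylbut-2-en-1-ol (prenol) | CC(C)=CCO | starting material
2 | N-bromosuccinimide | O=C1CCC(=O)N1Br | starting material
3 | chlorotitanium triisopropoxide, ClTi(OiPr)3 | CC(C)O[Ti](Cl)(OC(C)C)OC(C)C | starting material
4 | (2S)-2-bromo-3-chloro-3-methylbutan-1-ol | OC[C@H](Br)C(C)(C)Cl | intermediate
5 | anisole | COc1ccccc1 | starting material
6 | (2R)-2-bromo-3-(4-methoxyphenyl)-3-methylbutan-1-ol | OC[C@H](Br)C(C)(C)c1ccc(OC)cc1 | intermediate
7 | trifluoromethanesulfonic anhydride | O=S(=O)(OS(=O)(=O)C(F)(F)F)C(F)(F)F | starting material
8 | (2R)-2-bromo-3-(4-methoxyphenyl)-3-methylbutyl trifluoromethanesulfonate | FC(F)(F)S(=O)(=O)OC[C@H](Br)C(C)(C)c1ccc(OC)cc1 | intermediate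
9 | 1-propynyllithium | [Li]C#CC | starting material
10 | water | O | starting material
11 | 1-[(3S)-3-bromo-2-methylhept-5-yn-2-yl]-4-methoxybenzene (formed in the flask, not isolated) | CC#CC[C@H](Br)C(C)(C)c1ccc(OC)cc1 | intermediate
12 | (10S)-10-bromo-7,11,11-trimethylspiro[5.5]undeca-1,4,7-trien-3-one | CC1=CC[C@H](Br)C(C)(C)C12C=CC(=O)C=C2 | intermediate
13 | diethoxy(methyl)silane | CCO[SiH](C)OCC | starting material
14 | diethoxy(methyl){[(6R,10S)-10-bromo-7,11,11-trimethylspiro[5.5]undeca-1,3,7-trien-3-yl]oxy}silane (formed in the flask, not isolated) | CC1=CC[C@H](Br)C(C)(C)[C@@]12CC=C(O[Si](C)(OCC)OCC)C=C2 | intermediate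
15 | (6R,10S)-10-bromo-7,11,11-trimethylspiro[5.5]undeca-1,7-dien-3-one | CC1=CC[C@H](Br)C(C)(C)[C@@]12CCC(=O)C=C2 | intermediate
16 | diethoxy(methyl){[(6R,10S)-10-bromo-7,11,11-trimethylspiro[5.5]undeca-2,7-dien-3-yl]oxy}silane (formed in the flask, not isolated) | CC1=CC[C@H](Br)C(C)(C)[C@@]12CCC(O[Si](C)(OCC)OCC)=CC2 | intermediate
17 | (2R,6R,10S)-2,10-dibromo-7,11,11-trimethylspiro[5.5]undec-7-en-3-one | CC1=CC[C@H](Br)C(C)(C)[C@@]12CCC(=O)[C@H](Br)C2 | intermediate
18 | trimethylaluminium | C[Al](C)C | starting material
19 | (2R,3R,6R,10S)-2,10-dibromo-3,7,11,11-tetramethylspiro[5.5]undec-7-en-3-ol | CC1=CC[C@H](Br)C(C)(C)[C@@]12CC[C@@](C)(O)[C@H](Br)C2 | target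

## Totals and risks

Total step count: 7. Longest linear sequence: 7 steps (from prenol).

Steps most likely to fail:

1. Step 4 (Proposed new method). The ring-closing event may take the 5-exo course at the proximal alkyne carbon or be overtaken by hydration of the alkyne, and elimination of triflic acid may compete with the alkynylation. The fallback sets out from 8 and returns at 12. Compound 8 is alkylated with 3-lithio-1-(trimethylsilyl)propyne (from 1-(trimethylsilyl)propyne and n-BuLi, THF, −78 °C), a propargyl anion that reacts at its CH2 terminus, to give [(5S)-5-bromo-6-(4-methoxyphenyl)-6-methylhept-1-yn-1-yl]trimethylsilane F1. K2CO3 in methanol then gives the terminal alkyne 1-[(3S)-3-bromo-2-methylhept-6-yn-2-yl]-4-methoxybenzene F2. With a terminal alkyne on a four-atom tether the (Ph3P)AuNTf2/water ipso-closure has to occur at the internal alkyne carbon (6-exo-dig, the regiochemistry established for gold-catalysed ipso-closures of para-oxygenated aryl alkynes), which should give (10S)-10-bromo-11,11-dimethyl-7-methylidenespiro[5.5]undeca-1,4-dien-3-one F3. RhCl3·3H2O in ethanol at 70 °C is then used to move the exocyclic double bond into ring A, giving 12.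

2. Step 5 (Proposed new method). The hydride may fail to discriminate between the two dienone arms, or the second arm may be reduced as well. The fallback sets out from 12 and returns at 17. Both dienone double bonds are reduced with an achiral copper hydride (Cu(OAc)2, 1,2-bis(diphenylphosphino)benzene, excess (EtO)2MeSiH, t-BuOH, then dilute HCl) to (10S)-10-bromo-7,11,11-trimethylspiro[5.5]undec-7-en-3-one F4, in which C6 is not yet a stereocentre. Deprotonation selective between the two α-methylene groups with a chiral lithium amide (lithium bis[(1R)-1-phenylethyl]amide or its antipode, Me3SiCl present, THF, −100 °C), a known way to desymmetrise 4,4-disubstituted cyclohexanones, should give {[(6R,10S)-10-bromo-7,11,11-trimethylspiro[5.5]undeca-2,7-dien-3-yl]oxy}trimethylsilane F5. NBS in THF at −78 °C converts it into 17.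

3. Step 2. In the ionising solvent the electron-rich aryl group of the product may assist ionisation of the secondary bromide, leading to 1,2-aryl shift and erosion of configuration, and ortho attack or solvent capture may compete. The fallback sets out from 5 and returns at 6. AlCl3-mediated Friedel–Crafts alkylation of anisole with 3-methylbut-2-enoic acid gives 3-(4-methoxyphenyl)-3-methylbutanoic acid F6; LiAlH4 gives 3-(4-methoxyphenyl)-3-methylbutan-1-ol F7; Swern oxidation gives 3-(4-methoxyphenyl)-3-methylbutanal F8. Enamine-catalysed enantioselective α-bromination (diarylprolinol silyl ether catalyst, 4,4-dibromo-2,6-di-tert-butylcyclohexa-2,5-dienone, −40 °C) should give (2R)-2-bromo-3-(4-methoxyphenyl)-3-methylbutanal F9, which is reduced in the same flask with NaBH4 to 6.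

Further compounds
F1 | step 4 | [(5S)-5-bromo-6-(4-methoxyphenyl)-6-methylhept-1-yn-1-yl]trimethylsilane | C[Si](C)(C)C#CCC[C@H](Br)C(C)(C)c1ccc(OC)cc1
F2 | step 4 | 1-[(3S)-3-bromo-2-methylhept-6-yn-2-yl]-4-methoxybenzene | C#CCC[C@H](Br)C(C)(C)c1ccc(OC)cc1
F3 | step 4 | (10S)-10-bromo-11,11-dimethyl-7-methylidenespiro[5.5]undeca-1,4-dien-3-one | C=C1CC[C@H](Br)C(C)(C)C12C=CC(=O)C=C2
F4 | step 5 | (10S)-10-bromo-7,11,11-trimethylspiro[5.5]undec-7-en-3-one | CC1=CC[C@H](Br)C(C)(C)C12CCC(=O)CC2
F5 | step 5 | {[(6R,10S)-10-bromo-7,11,11-trimethylspiro[5.5]undeca-2,7-dien-3-yl]oxy}trimethylsilane | CC1=CC[C@H](Br)C(C)(C)[C@@]12CCC(O[Si](C)(C)C)=CC2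
F6 | step 2 | 3-(4-methoxyphenyl)-3-methylbutanoic acid | COc1ccc(cc1)C(C)(C)CC(=O)O
F7 | step 2 | 3-(4-methoxyphenyl)-3-methylbutan-1-ol | COc1ccc(cc1)C(C)(C)CCO
F8 | step 2 | 3-(4-methoxyphenyl)-3-methylbutanal | COc1ccc(cc1)C(C)(C)CC=O
F9 | step 2 | (2R)-2-bromo-3-(4-methoxyphenyl)-3-methylbutanal | O=C[C@H](Br)C(C)(C)c1ccc(OC)cc1
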